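**Retrosynthetic overview**

1. The strategy rests on one feature: in both flavan units the stereogenic C2 (between ring oxygen O1 and the oxygenated C3) is bonded directly to an sp2 carbon of the benzotropolone, C1 of its benzene ring for the galloylated flavan and C7 of its tropolone ring for the other.
2. Target ⇐ hydrogenolysis of eleven benzyl ethers ⇐ galloylation of the single C3 hydroxyl that was carried as a silyl ether ⇐ fully protected bis-flavan benzotropolone.
3. Protected bis-flavan ⇐ one-pot stereoretentive Pd/Cu coupling of a 1-iodo-7-bromo-tris(benzyloxy)benzotropolone with two preformed cis-2-(tributylstannyl)chromans (3-OTBS at C1 first, 3-OBn at C7 second).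
4. Core ⇐ 2-bromo-4,5-dimethoxybenzaldehyde: seven-membered ring closed by Friedel–Crafts acylation, Br→I exchange at C1, oxidation to the 1,2-dione, bromination–dehydrobromination to the 7-bromotropolone.
5. Stannanes ⇐ 3,5-bis(benzyloxy)phenol + methyl (R)-glycidate (source of C3): pyran ring closed by lactonisation, C2–Sn set cis by reductive lithiation of the C3 alkoxide; the seven-membered ring and the pyran rings are made first, no ring is formed in or after the coupling.

Key step: step 17

Remark: the tropolone is written throughout as the 5-oxo-6-hydroxy (6-alkoxy) tautomer of the given SMILES; 3,5-bis(benzyloxy)phenol and 3,4,5-tris(benzyloxy)benzoic acid (the benzylated forms of phloroglucinol and gallic acid) are taken as purchased.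

**Route**

Step 1
Reactants: 1 2-bromo-4,5-dimethoxybenzaldehyde
Product: 2 5-(2-bromo-4,5-dimethoxyphenyl)pent-4-enoic acid (E/Z mixture)
Conditions: (3-carboxypropyl)triphenylphosphonium bromide, KOtBu (2.2 equiv), THF, 0 → 20 °C; aq. HCl
Reagents that add atoms: (3-carboxypropyl)triphenylphosphonium bromide, OC(=O)CCC[P+](c1ccccc1)(c1ccccc1)c1ccccc1.[Br-]
Why: Wittig olefination of the aldehyde with the carboxylate-bearing ylide installs the five-carbon acid chain; the alkene geometry is immaterial because the double bond is saturated in step 2.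

Step 2
Reactants: 2 5-(2-bromo-4,5-dimethoxyphenyl)pent-4-enoic acid
Product: 3 5-(2-bromo-4,5-dimethoxyphenyl)pentanoic acid
Conditions: H2 (1 atm), RhCl(PPh3)3 (5 mol %), toluene/EtOH, 40 °C
Reagents that add atoms: none
Why: Homogeneous hydrogenation with RhCl(PPh3)3 should reduce the disubstituted alkene without hydrogenolysis of the aryl bromide.

Step 3
Reactants: 3 5-(2-bromo-4,5-dimethoxyphenyl)pentanoic acid
Product: 4 1-bromo-3,4-dimethoxy-6,7,8,9-tetrahydro-5H-benzo[7]annulen-5-one
Conditions: P2O5/MeSO3H (as solvent), 20 → 40 °C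
Reagents that add atoms: none
Why: Intramolecular Friedel–Crafts acylation closes the seven-membered ring at the only free carbon ortho to the side chain, which is activated by the adjacent methoxy group, while bromine blocks the other ortho carbon (the bromine-as-blocking-group tactic of 8-methoxytetralone syntheses).

Step 4
Reactants: 4 1-bromo-3,4-dimethoxy-6,7,8,9-tetrahydro-5H-benzo[7]annulen-5-one
Product: 5 1-iodo-3,4-dimethoxy-6,7,8,9-tetrahydro-5H-benzo[7]annulen-5-one
Conditions: NaI (2 equiv), CuI (5 mol %), trans-N,N'-dimethylcyclohexane-1,2-diamine (10 mol %), 1,4-dioxane, 110 °C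
Reagents that add atoms: sodium iodide, [Na+].[I-]
Why: Copper-catalysed aromatic Finkelstein exchange converts the aryl bromide into the iodide while no second halogen is present, so that the two sites of the later coupling differ in their halogen.

Step 5
Reactants: 5 1-iodo-3,4-dimethoxy-6,7,8,9-tetrahydro-5H-benzo[7]annulen-5-one
Product: 6 1-iodo-3,4-dimethoxy-8,9-dihydro-5H-benzo[7]annulene-5,6(7H)-dione
Conditions: SeO2 (1.5 equiv), 1,4-dioxane/H2O, 100 °C
Reagents that add atoms: selenium dioxide, O=[Se]=O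
Why: Riley oxidation with SeO2 oxidises the only α-methylene (C6) of the aryl ketone to the 1,2-dione, the classical precursor of a benzotropolone.

Step 6
Reactants: 6 1-iodo-3,4-dimethoxy-8,9-dihydro-5H-benzo[7]annulene-5,6(7H)-dione
Product: 9 7-bromo-6-hydroxy-1-iodo-3,4-dimethoxy-5H-benzo[7]annulen-5-one, via bromodione 7 (not isolated), via C7-unsubstituted tropolone 8 (not isolated)
Conditions: Br2 (2.1 equiv), AcOH, 20 → 90 °C
Reagents that add atoms: bromine, BrBr
Why: Bromination–dehydrobromination of a cycloheptane-1,2-dione is the classical tropolone synthesis: the enol is brominated at C7, loss of HBr and enolisation give the tropolone, and its α-carbon C7 (the only free position next to the hydroxyl) should take the second bromine faster than the acyl-deactivated arene or the C–I bond reacts.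

Step 7
Reactants: 9 7-bromo-6-hydroxy-1-iodo-3,4-dimethoxy-5H-benzo[7]annulen-5-one
Product: 10 7-bromo-3,4,6-trihydroxy-1-iodo-5H-benzo[7]annulen-5-one
Conditions: BBr3 (4 equiv), CH2Cl2, −78 → 20 °C; then H2O
Reagents that add atoms: none
Why: BBr3 cleavage of the two aryl methyl ethers frees the catechol so that all three oxygens can be carried as hydrogenolysable benzyl ethers; the aryl iodide and the bromotropolone are inert to BBr3.

Step 8
Reactants: 10 7-bromo-3,4,6-trihydroxy-1-iodo-5H-benzo[7]annulen-5-one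
Product: 11 3,4,6-tris(benzyloxy)-7-bromo-1-iodo-5H-benzo[7]annulen-5-one
Conditions: BnBr (4 equiv), K2CO3 (5 equiv), DMF, 60 °C
Reagents that add atoms: benzyl bromide, BrCc1ccccc1
Why: Williamson etherification of the two phenols and of the tropolonate; the tropolonate should be alkylated at O6 because the O5 ether would be an ortho-quinoid that lacks the benzene sextet.

Step 9
Reactants: 12 3,5-bis(benzyloxy)phenol
Product: 13 1,3-bis(benzyloxy)-5-(methoxymethoxy)benzene
Conditions: NaH, MOMCl, THF/DMF, 0 → 20 °C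
Reagents that add atoms: chloromethyl methyl ether, COCCl
Why: Williamson-type protection of the phenol as its methoxymethyl ether, which directs the metalation of step 10 and is removable by mild acid.

Step 10
Reactants: 13 1,3-bis(benzyloxy)-5-(methoxymethoxy)benzene; 14 methyl (2R)-oxirane-2-carboxylate (methyl (R)-glycidate, 0.8 equiv)
Product: 17 methyl (2R)-3-[2,4-bis(benzyloxy)-6-(methoxymethoxy)phenyl]-2-hydroxypropanoate, via aryllithium 15 (not isolated), via arylmagnesium bromide 16 (not isolated)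
Conditions: n-BuLi (1.1 equiv), THF, −10 → 0 °C; MgBr2·OEt2, −40 °C; CuBr·SMe2 (10 mol %), then 14, −40 → −10 °C; then H2O
Reagents that add atoms: none
Why: Directed ortho-metalation at a carbon flanked by the methoxymethoxy and a benzyloxy group (the better-coordinating acetal directs and the two such sites are equivalent), transmetalation to magnesium and copper-catalysed epoxide opening at the terminal CH2 should give the α-hydroxy ester; the future C3 stereocentre comes unchanged from the (R)-epoxide because its C–O bond is not broken.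

Step 11
Reactants: 17 methyl (2R)-3-[2,4-bis(benzyloxy)-6-(methoxymethoxy)phenyl]-2-hydroxypropanoate
Product: 19 (3R)-5,7-bis(benzyloxy)-3-hydroxychroman-2-one, via phenolic hydroxy ester 18 (not isolated)
Conditions: HCl (cat.), MeOH, 45 °C; then PPTS (cat.), toluene, 90 °C (−MeOH)
Reagents that add atoms: none
Why: Acid-catalysed acetal exchange removes the methoxymethyl group and the freed phenol lactonises onto the methyl ester (six-membered aryl lactone, driven by removal of methanol), which closes the pyran ring without touching the stereocentre.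

Step 12
Reactants: 19 (3R)-5,7-bis(benzyloxy)-3-hydroxychroman-2-one
Product: 20 (3R)-5,7-bis(benzyloxy)chromane-2,3-diol (anomer mixture)
Conditions: i-Bu2AlH (2.3 equiv), CH2Cl2, −78 °C; aq. potassium sodium tartrate
Reagents that add atoms: none
Why: Partial reduction of the lactone with i-Bu2AlH at −78 °C should stop at the lactol because the aluminium hemiacetal, held by the neighbouring aluminium alkoxide, does not collapse before work-up.

Step 13
Reactants: 20 (3R)-5,7-bis(benzyloxy)chromane-2,3-diol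
Product: 21 (3R)-5,7-bis(benzyloxy)-2-(phenylsulfanyl)chroman-3-ol (C2 epimer mixture)
Conditions: PhSH (1.15 equiv), BF3·OEt2 (0.2 equiv), 4 Å MS, CH2Cl2, −40 → 0 °C
Reagents that add atoms: thiophenol, Sc1ccccc1
Why: Acid-catalysed thioacetalisation (thioglycoside formation) through the C2 oxocarbenium ion replaces only the hemiacetal hydroxyl; the C2 configuration is of no consequence because it is erased in step 14, and near-stoichiometric thiol at low temperature guards against ring opening to the dithioacetal.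

Step 14
Reactants: 21 (3R)-5,7-bis(benzyloxy)-2-(phenylsulfanyl)chroman-3-ol
Product: 24 (2R,3R)-5,7-bis(benzyloxy)-2-(tributylstannyl)chroman-3-ol, via lithium alkoxide 22 (not isolated), via C2-lithio alkoxide 23 (not isolated)
Conditions: n-BuLi (1.05 equiv), THF, −78 °C; lithium naphthalenide (LiC10H8, 2.2 equiv), −78 °C; Bu3SnCl (1.1 equiv), −78 °C; then H2O
Reagents that add atoms: tributyltin chloride, CCCC[Sn](Cl)(CCCC)CCCC
Why: Reductive lithiation of the O,S-acetal after deprotonation of the C3 hydroxyl (the dianion tactic used for 1,2-cis glycosyl stannanes): the C2 radical is reduced to the pseudo-axial C–Li bond, which in the half-chair with the C3 lithium alkoxide pseudo-equatorial is cis to it and is held by Li–O bridging, the alkoxide cannot leave as Li2O so β-elimination is blocked, and Bu3SnCl should trap the configurationally stable α-alkoxy organolithium with retention to set the 2,3-cis (2R) centre, any trans isomer being removed by chromatography.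

Step 15
Reactants: 24 (2R,3R)-5,7-bis(benzyloxy)-2-(tributylstannyl)chroman-3-ol (one portion)
Product: 25 tert-butyl{[(2R,3R)-5,7-bis(benzyloxy)-2-(tributylstannyl)chroman-3-yl]oxy}dimethylsilane
Conditions: TBSOTf, 2,6-lutidine, CH2Cl2, −78 → 0 °C
Reagents that add atoms: tert-butyldimethylsilyl trifluoromethanesulfonate, CC(C)(C)[Si](C)(C)OS(=O)(=O)C(F)(F)F
Why: Silylation of the hindered secondary alcohol with the silyl triflate under buffered conditions leaves the C–Sn bond and both stereocentres untouched and labels this C3 oxygen for later galloylation.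

Step 16
Reactants: 24 (2R,3R)-5,7-bis(benzyloxy)-2-(tributylstannyl)chroman-3-ol (other portion)
Product: 26 tributyl[(2R,3R)-3,5,7-tris(benzyloxy)chroman-2-yl]stannane
Conditions: NaH, BnBr, Bu4NI (cat.), THF/DMF, 0 → 20 °C
Reagents that add atoms: benzyl bromide, BrCc1ccccc1
Why: Williamson benzylation of the sodium alkoxide; a β-stannyl alkoxide in the cis (syn-clinal) arrangement should not undergo the anti destannylative elimination that acid would trigger.

Step 17
Reactants: 11 3,4,6-tris(benzyloxy)-7-bromo-1-iodo-5H-benzo[7]annulen-5-one; 25 tert-butyl{[(2R,3R)-5,7-bis(benzyloxy)-2-(tributylstannyl)chroman-3-yl]oxy}dimethylsilane; 26 tributyl[(2R,3R)-3,5,7-tris(benzyloxy)chroman-2-yl]stannane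
Product: 28 3,4,6-tris(benzyloxy)-1-[(2R,3R)-5,7-bis(benzyloxy)-3-[(tert-butyldimethylsilyl)oxy]chroman-2-yl]-7-[(2R,3R)-3,5,7-tris(benzyloxy)chroman-2-yl]-5H-benzo[7]annulen-5-one, via C1-coupled bromide 27 (not isolated)
Conditions: Pd2(dba)3 (5 mol %), JackiePhos (20 mol %), CuCl (3 equiv), KF (4 equiv), 1,4-dioxane, 110 °C, 25 (1.05 equiv); then 26 (1.5 equiv), 110 °C, one pot
Reagents that add atoms: none
Why: Zerovalent palladium bearing JackiePhos inserts into the C1–I bond, CuCl and KF assist transfer of the chromanyl group from tin through a closed transition state that retains configuration at C2, and reductive elimination gives bromide 27, after which the same cycle engages the C7–Br bond (a vinylogous acyl bromide of the 2-alkoxytropone) with 26. The closest known reaction type is the stereoretentive Stille-type coupling of configurationally stable anomeric (α-alkoxy) stannanes with aryl halides under this Pd2(dba)3/JackiePhos/CuCl/KF system. No ring is closed and no stereocentre is created: both C2 centres were set in step 14 and are carried over with retention, so the cis C2/C3 relationship of each stannane becomes the 2,3-cis relationship of each flavan. The step needs site selectivity, which rests on the faster oxidative addition of the aryl iodide than of the bromide (the usual order in bromo-iodo arenes and heteroarenes) and on charging 25 before 26. It also needs suppression of β-elimination of the C3 oxygen, the only β-substituent syn to palladium in the cis ring, which the bulky electron-poor biarylphosphine should provide. The silyl ether on the C1 flavan and the benzyl ether on the C7 flavan mark which hydroxyl is galloylated later.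

Step 18
Reactants: 28 (protected bis-flavan with one silyl ether)
Product: 29 3,4,6-tris(benzyloxy)-1-[(2R,3R)-5,7-bis(benzyloxy)-3-hydroxychroman-2-yl]-7-[(2R,3R)-3,5,7-tris(benzyloxy)chroman-2-yl]-5H-benzo[7]annulen-5-one
Conditions: HF·pyridine, pyridine/THF, 0 → 20 °C
Reagents that add atoms: none
Why: Fluoride-mediated desilylation under buffered, mildly acidic conditions should free only the silyl-labelled C3 hydroxyl, since benzyl ethers and the alkoxytropone are stable to HF·pyridine.

Step 19
Reactants: 29 (mono-alcohol); 30 3,4,5-tris(benzyloxy)benzoic acid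
Product: 31 (2R,3R)-5,7-bis(benzyloxy)-2-{3,4,6-tris(benzyloxy)-5-oxo-7-[(2R,3R)-3,5,7-tris(benzyloxy)chroman-2-yl]-5H-benzo[7]annulen-1-yl}chroman-3-yl 3,4,5-tris(benzyloxy)benzoate
Conditions: DCC, DMAP, CH2Cl2, 20 °C
Reagents that add atoms: none
Why: Steglich esterification acylates the single free secondary hydroxyl, the standard way to gallates of protected epicatechin-type alcohols, and C3 keeps its configuration because its C–O bond is not broken.

Step 20
Reactants: 31 (perbenzylated gallate)
Product: 32 (2R,3R)-5,7-dihydroxy-2-{3,4,6-trihydroxy-5-oxo-7-[(2R,3R)-3,5,7-trihydroxychroman-2-yl]-5H-benzo[7]annulen-1-yl}chroman-3-yl 3,4,5-trihydroxybenzoate (CNP0217128.1)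
Conditions: H2 (1 atm), Pd(OH)2/C, THF/MeOH, 20 °C
Reagents that add atoms: none
Why: Hydrogenolysis of the eleven benzyl ethers under neutral conditions at 1 atm should leave the gallate ester, the benzylic C2–O bonds of the chroman rings and the tropolone intact when stopped at full debenzylation.

**Compound list**

1 | 2-bromo-4,5-dimethoxybenzaldehyde | COc1cc(Br)c(C=O)cc1OC | starting material
2 | 5-(2-bromo-4,5-dimethoxyphenyl)pent-4-enoic acid (E/Z mixture) | COc1cc(Br)c(C=CCCC(=O)O)cc1OC | intermediate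
3 | 5-(2-bromo-4,5-dimethoxyphenyl)pentanoic acid | COc1cc(Br)c(CCCCC(=O)O)cc1OC | intermediate
4 | 1-bromo-3,4-dimethoxy-6,7,8,9-tetrahydro-5H-benzo[7]annulen-5-one | COc1cc(Br)c2CCCCC(=O)c2c1OC | intermediate
5 | 1-iodo-3,4-dimethoxy-6,7,8,9-tetrahydro-5H-benzo[7]annulen-5-one | COc1cc(I)c2CCCCC(=O)c2c1OC | intermediate
6 | 1-iodo-3,4-dimethoxy-8,9-dihydro-5H-benzo[7]annulene-5,6(7H)-dione | COc1cc(I)c2CCCC(=O)C(=O)c2c1OC | intermediate
7 | 7-bromo-1-iodo-3,4-dimethoxy-8,9-dihydro-5H-benzo[7]annulene-5,6(7H)-dione (racemic) | COc1cc(I)c2CCC(Br)C(=O)C(=O)c2c1OC | intermediate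
8 | 6-hydroxy-1-iodo-3,4-dimethoxy-5H-benzo[7]annulen-5-one | COc1cc(I)c2cccc(O)c(=O)c2c1OC | intermediate
9 | 7-bromo-6-hydroxy-1-iodo-3,4-dimethoxy-5H-benzo[7]annulen-5-one | COc1cc(I)c2ccc(Br)c(O)c(=O)c2c1OC | intermediate
10 | 7-bromo-3,4,6-trihydroxy-1-iodo-5H-benzo[7]annulen-5-one | Oc1cc(I)c2ccc(Br)c(O)c(=O)c2c1O | intermediate
11 | 3,4,6-tris(benzyloxy)-7-bromo-1-iodo-5H-benzo[7]annulen-5-one | Ic1cc(OCc2ccccc2)c(OCc2ccccc2)c2c(=O)c(OCc3ccccc3)c(Br)ccc12 | intermediate
12 | 3,5-bis(benzyloxy)phenol | Oc1cc(OCc2ccccc2)cc(OCc2ccccc2)c1 | starting material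
13 | 1,3-bis(benzyloxy)-5-(methoxymethoxy)benzene | COCOc1cc(OCc2ccccc2)cc(OCc2ccccc2)c1 | intermediate
14 | methyl (2R)-oxirane-2-carboxylate | COC(=O)[C@H]1CO1 | starting material
15 | [2,4-bis(benzyloxy)-6-(methoxymethoxy)phenyl]lithium | [Li]c1c(OCOC)cc(OCc2ccccc2)cc1OCc1ccccc1 | intermediate
16 | [2,4-bis(benzyloxy)-6-(methoxymethoxy)phenyl]magnesium bromide | Br[Mg]c1c(OCOC)cc(OCc2ccccc2)cc1OCc1ccccc1 | intermediate
17 | methyl (2R)-3-[2,4-bis(benzyloxy)-6-(methoxymethoxy)phenyl]-2-hydroxypropanoate | COC(=O)[C@H](O)Cc1c(OCOC)cc(OCc2ccccc2)cc1OCc1ccccc1 | intermediate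
18 | methyl (2R)-3-[2,4-bis(benzyloxy)-6-hydroxyphenyl]-2-hydroxypropanoate | COC(=O)[C@H](O)Cc1c(O)cc(OCc2ccccc2)cc1OCc1ccccc1 | intermediate
19 | (3R)-5,7-bis(benzyloxy)-3-hydroxychroman-2-one | O=C1Oc2cc(OCc3ccccc3)cc(OCc3ccccc3)c2C[C@H]1O | intermediate
20 | (3R)-5,7-bis(benzyloxy)chromane-2,3-diol (anomer mixture) | OC1Oc2cc(OCc3ccccc3)cc(OCc3ccccc3)c2C[C@H]1O | intermediate
21 | (3R)-5,7-bis(benzyloxy)-2-(phenylsulfanyl)chroman-3-ol (C2 epimer mixture) | O[C@@H]1Cc2c(OCc3ccccc3)cc(OCc3ccccc3)cc2OC1Sc1ccccc1 | intermediate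
22 | lithium (3R)-5,7-bis(benzyloxy)-2-(phenylsulfanyl)chroman-3-olate | [Li]O[C@@H]1Cc2c(OCc3ccccc3)cc(OCc3ccccc3)cc2OC1Sc1ccccc1 | intermediate
23 | lithium (2R,3R)-5,7-bis(benzyloxy)-2-lithiochroman-3-olate | [Li]O[C@@H]1Cc2c(OCc3ccccc3)cc(OCc3ccccc3)cc2O[C@@H]1[Li] | intermediate
24 | (2R,3R)-5,7-bis(benzyloxy)-2-(tributylstannyl)chroman-3-ol | O[C@@H]1Cc2c(OCc3ccccc3)cc(OCc3ccccc3)cc2O[C@@H]1[Sn](CCCC)(CCCC)CCCC | intermediate
25 | tert-butyl{[(2R,3R)-5,7-bis(benzyloxy)-2-(tributylstannyl)chroman-3-yl]oxy}dimethylsilane | CC(C)(C)[Si](C)(C)O[C@@H]1Cc2c(OCc3ccccc3)cc(OCc3ccccc3)cc2O[C@@H]1[Sn](CCCC)(CCCC)CCCC | intermediate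
26 | tributyl[(2R,3R)-3,5,7-tris(benzyloxy)chroman-2-yl]stannane | CCCC[Sn](CCCC)(CCCC)[C@H]1Oc2cc(OCc3ccccc3)cc(OCc3ccccc3)c2C[C@H]1OCc1ccccc1 | intermediate
27 | 3,4,6-tris(benzyloxy)-1-[(2R,3R)-5,7-bis(benzyloxy)-3-[(tert-butyldimethylsilyl)oxy]chroman-2-yl]-7-bromo-5H-benzo[7]annulen-5-one | CC(C)(C)[Si](C)(C)O[C@@H]1Cc2c(OCc3ccccc3)cc(OCc3ccccc3)cc2O[C@@H]1c1cc(OCc2ccccc2)c(OCc2ccccc2)c2c(=O)c(OCc3ccccc3)c(Br)ccc12 | intermediate
28 | 3,4,6-tris(benzyloxy)-1-[(2R,3R)-5,7-bis(benzyloxy)-3-[(tert-butyldimethylsilyl)oxy]chroman-2-yl]-7-[(2R,3R)-3,5,7-tris(benzyloxy)chroman-2-yl]-5H-benzo[7]annulen-5-one | CC(C)(C)[Si](C)(C)O[C@@H]1Cc2c(OCc3ccccc3)cc(OCc3ccccc3)cc2O[C@@H]1c1cc(OCc2ccccc2)c(OCc2ccccc2)c2c(=O)c(OCc3ccccc3)c([C@H]3Oc4cc(OCc5ccccc5)cc(OCc5ccccc5)c4C[C@H]3OCc3ccccc3)ccc12 | intermediate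
29 | 3,4,6-tris(benzyloxy)-1-[(2R,3R)-5,7-bis(benzyloxy)-3-hydroxychroman-2-yl]-7-[(2R,3R)-3,5,7-tris(benzyloxy)chroman-2-yl]-5H-benzo[7]annulen-5-one | O[C@@H]1Cc2c(OCc3ccccc3)cc(OCc3ccccc3)cc2O[C@@H]1c1cc(OCc2ccccc2)c(OCc2ccccc2)c2c(=O)c(OCc3ccccc3)c([C@H]3Oc4cc(OCc5ccccc5)cc(OCc5ccccc5)c4C[C@H]3OCc3ccccc3)ccc12 | intermediate
30 | 3,4,5-tris(benzyloxy)benzoic acid | OC(=O)c1cc(OCc2ccccc2)c(OCc2ccccc2)c(OCc2ccccc2)c1 | starting material
31 | (2R,3R)-5,7-bis(benzyloxy)-2-{3,4,6-tris(benzyloxy)-5-oxo-7-[(2R,3R)-3,5,7-tris(benzyloxy)chroman-2-yl]-5H-benzo[7]annulen-1-yl}chroman-3-yl 3,4,5-tris(benzyloxy)benzoate | O=C(O[C@@H]1Cc2c(OCc3ccccc3)cc(OCc3ccccc3)cc2O[C@@H]1c1cc(OCc2ccccc2)c(OCc2ccccc2)c2c(=O)c(OCc3ccccc3)c([C@H]3Oc4cc(OCc5ccccc5)cc(OCc5ccccc5)c4C[C@H]3OCc3ccccc3)ccc12)c1cc(OCc2ccccc2)c(OCc2ccccc2)c(OCc2ccccc2)c1 | intermediate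
32 | (2R,3R)-5,7-dihydroxy-2-{3,4,6-trihydroxy-5-oxo-7-[(2R,3R)-3,5,7-trihydroxychroman-2-yl]-5H-benzo[7]annulen-1-yl}chroman-3-yl 3,4,5-trihydroxybenzoate (CNP0217128.1) | O=C(O[C@@H]1Cc2c(O)cc(O)cc2O[C@@H]1c1cc(O)c(O)c2c(=O)c(O)c([C@H]3Oc4cc(O)cc(O)c4C[C@H]3O)ccc12)c1cc(O)c(O)c(O)c1 | target

**Totals and risks**

Total step count: 20. Longest linear sequence: 12 steps (steps 1–8, then 17–20); the stannane arm (steps 9–16) is convergent.

Steps most likely to fail:

1. Step 17. Oxidative addition at the C7 bromide may compete while the C1 iodide is still present, so that the two stannanes are spread over both sites; β-elimination of the C3 oxygen from the alkylpalladium or protodestannylation of the hindered silyloxy stannane may also erode the coupling. Fallback, setting out from bromide 4 and coming back at 28: if the C7 bromide proves as reactive as the iodide, that reactivity is used instead of fought, with bromine at both sites and two isolated couplings. The halogen exchange is left out. SeO2 oxidation of 4 gives 1-bromo-3,4-dimethoxy-8,9-dihydro-5H-benzo[7]annulene-5,6(7H)-dione F1, Br2 in AcOH gives 1,7-dibromo-6-hydroxy-3,4-dimethoxy-5H-benzo[7]annulen-5-one F2, BBr3 gives 1,7-dibromo-3,4,6-trihydroxy-5H-benzo[7]annulen-5-one F3, and BnBr/K2CO3 gives 3,4,6-tris(benzyloxy)-1,7-dibromo-5H-benzo[7]annulen-5-one F4. With Pd2(dba)3/JackiePhos/CuCl/KF at 80–90 °C the activated C7 bromide is coupled first, now with 26, to give the isolated 3,4,6-tris(benzyloxy)-1-bromo-7-[(2R,3R)-3,5,7-tris(benzyloxy)chroman-2-yl]-5H-benzo[7]annulen-5-one F5. A separate coupling of its unactivated aryl bromide with 25 at 110 °C then gives 28.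

2. Step 14. The reduction of the C2 radical may show poor facial selectivity (cis/trans mixture at C2), and electron transfer from the arene radical anion may cleave aryl benzyl ethers. Fallback, setting out from lactone 19 and coming back at 25 (and from 25 at 24): the C2–Sn bond is made by inversion instead of by axial lithiation. TBSCl/imidazole gives (3R)-5,7-bis(benzyloxy)-3-[(tert-butyldimethylsilyl)oxy]chroman-2-one F6, and i-Bu2AlH at −78 °C gives (3R)-5,7-bis(benzyloxy)-3-[(tert-butyldimethylsilyl)oxy]chroman-2-ol F7. (COCl)2 with catalytic DMF gives the thermodynamically preferred trans-diaxial chloride (2S,3R)-5,7-bis(benzyloxy)-3-[(tert-butyldimethylsilyl)oxy]-2-chlorochromane F8. SN2 displacement with Bu3SnLi at −78 °C inverts C2 and gives the cis stannane 25 directly; Bu4NF on a portion of 25 gives 24 for step 16.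

3. Step 6. Bromine may attack the arene or displace iodine at C1 in competition with the enol bromination–dehydrobromination sequence, and hot HBr/AcOH may cleave methyl ethers or over-brominate. Fallback, setting out from dione 6 and coming back at 9: the two oxidation events are separated and elemental bromine is avoided. CuBr2 (2 equiv, EtOAc/CHCl3, reflux) monobrominates C7 to give bromodione 7, now isolated; Li2CO3/LiBr in DMF at 100 °C eliminates HBr to give tropolone 8, now isolated; NBS (1 equiv, MeCN, 0 °C) brominates the tropolone α-carbon to give 9. No compound outside the compound list is made (F0).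

**Further compounds**

F1 | step 17 | 1-bromo-3,4-dimethoxy-8,9-dihydro-5H-benzo[7]annulene-5,6(7H)-dione | COc1cc(Br)c2CCCC(=O)C(=O)c2c1OC
F2 | step 17 | 1,7-dibromo-6-hydroxy-3,4-dimethoxy-5H-benzo[7]annulen-5-one | COc1cc(Br)c2ccc(Br)c(O)c(=O)c2c1OC
F3 | step 17 | 1,7-dibromo-3,4,6-trihydroxy-5H-benzo[7]annulen-5-one | Oc1cc(Br)c2ccc(Br)c(O)c(=O)c2c1O
F4 | step 17 | 3,4,6-tris(benzyloxy)-1,7-dibromo-5H-benzo[7]annulen-5-one | Brc1cc(OCc2ccccc2)c(OCc2ccccc2)c2c(=O)c(OCc3ccccc3)c(Br)ccc12
F5 | step 17 | 3,4,6-tris(benzyloxy)-1-bromo-7-[(2R,3R)-3,5,7-tris(benzyloxy)chroman-2-yl]-5H-benzo[7]annulen-5-one | Brc1cc(OCc2ccccc2)c(OCc2ccccc2)c2c(=O)c(OCc3ccccc3)c([C@H]3Oc4cc(OCc5ccccc5)cc(OCc5ccccc5)c4C[C@H]3OCc3ccccc3)ccc12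
F6 | step 14 | (3R)-5,7-bis(benzyloxy)-3-[(tert-butyldimethylsilyl)oxy]chroman-2-one | CC(C)(C)[Si](C)(C)O[C@@H]1Cc2c(OCc3ccccc3)cc(OCc3ccccc3)cc2OC1=O
F7 | step 14 | (3R)-5,7-bis(benzyloxy)-3-[(tert-butyldimethylsilyl)oxy]chroman-2-ol | CC(C)(C)[Si](C)(C)O[C@@H]1Cc2c(OCc3ccccc3)cc(OCc3ccccc3)cc2OC1O
F8 | step 14 | (2S,3R)-5,7-bis(benzyloxy)-3-[(tert-butyldimethylsilyl)oxy]-2-chlorochromane | CC(C)(C)[Si](C)(C)O[C@@H]1Cc2c(OCc3ccccc3)cc(OCc3ccccc3)cc2O[C@H]1Cl
F0 | step 6 | none | none
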